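A small charge of Q has to pass through a large charge of G many times over, so I counted turnovers: L made per Q charged.

| flask | G | Q | remark | time |
|---|---|---|---|---|
| oak | 0.20 M | 0.087 mM | run made earlier |  |
| larch | 0.20 M | 0.092 mM | run made earlier |  |
| ash | 0.20 M | 0.081 mM | run made earlier |  |
| Friday's | 0.20 M | 0.080 mM |  | 15 h |
| Tuesday's | 0.20 M | 0.11 mM |  | 8.0 h |

| run | time / h | L / % |
|---|---|---|
| oak | 0.667 | 5.9 |
| oak | 1.33 | 14.0 |
| oak | 2.50 | 26.0 |
| oak | 4.00 | 39.8 |
| oak | 8.00 | 74.3 |
| larch | 0.667 | 8.8 |
| larch | 2.00 | 21.6 |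
| larch | 4.00 | 42.8 |
| larch | 6.00 | 61.6 |
| larch | 8.00 | 76.8 |
| ash | 0.667 | 6.6 |
| ash | 1.33 | 13.2 |
| ash | 2.50 | 23.5 |
| ash | 4.00 | 37.6 |
| ash | 8.00 | 70.2 |

(scatter of a reading: 0.5 percentage points)

- a reading or a percentage of L counts all its forms, free or not

- which of the two ends with the higher amount of L, in percent of the G charged ("neither" if they lie within 2 percentage points) (Friday's / Tuesday's / neither)
- L at the end, in percent of the G charged, Friday's
- L at the end, in percent of the G charged, Tuesday's

One thing looked contradictory. Friday's flask held less Q than Tuesday's, 0.080 mM against 0.11 mM, and each Q in it had to make 2500 turnovers against 1820 in Tuesday's, yet I expected Friday's to end higher. The earlier runs cleared this up. Over the first 4.00 h, L made per Q per hour (the turnover frequency, w) read 229 h⁻¹ in oak, 233 h⁻¹ in larch and 232 h⁻¹ in ash, so I took their mean, 231 h⁻¹, as a reading. Multiplying w by the time and dividing by the turnovers demanded gave 1.39 for Friday's and 1.02 for Tuesday's; this ratio is the turnover budget, B, turnovers on offer over turnovers demanded. But larch bought less than its budget offered: there w read 165 h⁻¹ between 6.00 h and 8.00 h, and a budget of 0.851 had bought 76.8%. So I expected Tuesday's to end short of its whole charge of G and Friday's to end above Tuesday's.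

The forecast named Friday's, with 98% for Friday's and 88% for Tuesday's, judging that “the catalyst is near saturation”.

The flask gave 97.4% for Friday's and 86.9% for Tuesday's, so Friday's ended higher, as forecast.

    G + Q → D (k = 9000 M⁻¹ h⁻¹)
    D ⇌ X (K = 0.360, k = 640 h⁻¹)
    X → Q + L (k = 1900 h⁻¹)
    Q + L ⇌ Z (K = 2.20 M⁻¹, k = 1.50 M⁻¹ h⁻¹)

Here D and X are bound forms of the catalyst and Z is Q holding L. At 15.0 h, Z held 24.6% of the catalyst in Friday's flask. Friday's had spent 70.2% of its budget, and Tuesday's 85.5%.

With 0.50 M of G in place of Tuesday's charge, the budget is 0.407, less than one, which points to about 40.7% of that G as L. The computed flask gave 45.1%, with 55% of its G still free.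

The numbers in the tables are calculated for an exercise; scatter was added.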